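(The earlier runs and the new flask were generated by integration for substances that don't exist, and the scatter is random.)

The ratio of the two rate constants, the selectivity factor, tells us how far right-handed substrate must fall before the excess is good.

| flask | left-handed substrate | right-handed substrate | solid reagent | free catalyst | impurity | remark | time |
|---|---|---|---|---|---|---|---|
| elm | 0.19 M | 0.19 M | 0.38 M | 6.1 mM | 4.8 mM | run made earlier |  |
| birch | 0.19 M | 0.19 M | 0.85 M | 6.1 mM | 4.8 mM | run made earlier |  |
| flask | 0.19 M | 0.19 M | 0.570 M | 6.1 mM | 4.8 mM |  | 10 h |

| run | time / h | right-handed substrate / % | left-handed substrate / % | left-handed product / % |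
|---|---|---|---|---|
| elm | 2.50 | 43.4 | 7.9 | 41.9 |
| elm | 5.00 | 31.6 | 0.5 | 50.4 |
| elm | 8.00 | 19.5 | 0.3 | 50.2 |
| elm | 10.0 | 13.8 | 1.0 | 50.1 |
| birch | 0.833 | 48.3 | 33.9 | 16.7 |
| birch | 2.00 | 45.2 | 13.9 | 36.7 |
| birch | 4.00 | 36.1 | 0.4 | 48.9 |
| birch | 10.0 | 14.1 | 0.3 | 49.4 |

(each reading ± 0.5 percentage points)

- free catalyst is single-handed; left-handed substrate and right-handed substrate are mirror images of each other, charged as a racemate, each of them at the stated concentration
- as a solid, counted per litre of solution: solid reagent
- on the list of suspects stand: partner + free catalyst + left-handed substrate -> free catalyst + left-handed product; partner + free catalyst + right-handed substrate -> free catalyst + right-handed product; 2 free catalyst <-> resting dimer; solid reagent <-> partner; free catalyst + impurity -> spent catalyst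
- at the start none of the solid reagent is in solution

- whether the excess of right-handed substrate over left-handed substrate among what is left of the two reaches 99% by 10 h (no / yes)
- the highest excess of right-handed substrate over left-handed substrate among what is left of the two up to 10 h

Both suspect steps carry the same factors [partner] and [free catalyst]. So their rates stand in the ratio s[left-handed substrate]/[right-handed substrate], and the fraction left of the left-handed substrate is the fraction left of the right-handed one raised to the power s. Elm at 2.50 h gives s = 13.0. From this we reckon the crossing level, the right-handed substrate left, as a percentage of the total charged, when the excess reaches 99%: 32.2%.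

One objection is that elm has lost little right-handed substrate by then, and each reading scatters by 0.5 percentage points. But birch, with its different loading, gives 12.7 at 2.00 h, and its level is 31.8%.

A second objection is that elm reads 1.0% left-handed substrate at 10.0 h, which taken at face value is an excess of 86.5%. But no listed step forms left-handed substrate, so we treat that reading as scatter.

At the level, left-handed substrate stands at 0.162%, against a scatter of 0.5 points. We therefore watch right-handed substrate. Birch at 4.00 h still holds 36.1%, more than the level, and elm at 5.00 h reads 31.6%, less than the level. The flask has more solid reagent than elm and less than birch, so we expect the flask to cross near 5.00 h.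

The forecast reads s as about 12 where we read 13.0. It gives yes and 100%: “Nothing on the suspect list racemises, so the excess only rises.”

The flask gives yes and >99.9%, as forecast.

    partner + free catalyst + left-handed substrate → free catalyst + left-handed product (k = 8.91 M⁻² s⁻¹)
    partner + free catalyst + right-handed substrate → free catalyst + right-handed product (k = 0.681 M⁻² s⁻¹)
    2 free catalyst ⇌ resting dimer (K = 98.4 M⁻¹, k = 0.603 M⁻¹ s⁻¹)
    solid reagent ⇌ partner, rate k4*(cs4 - [partner]) while solid is left; crystals form when [partner] > cs4 (solubility = 0.0700 M, k = 5.12 × 10⁻⁴ s⁻¹)
    free catalyst + impurity → spent catalyst (k = 5.42 M⁻¹ s⁻¹)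

The flask reaches 99% at 4.81 h with 32.3% of right-handed substrate left, against our crossing level of 32.2%. Elm's reading of 31.6% at 5.00 h lies under that level by 0.60 points, against a scatter of 0.5 points, so by this rule elm stands about at the crossing then. In the flask, the left-handed step has half its turnover up to 10 h behind it at 1.27 h, sooner than the right-handed step at 4.88 h, and at 10.0 h the flask holds 13.9% of right-handed substrate.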